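The rate constants belong to no real substance; no experiment stands behind them.

The constants set a race for each living end J: it adds Q at 1.78 M⁻¹ s⁻¹, is capped by Q at 0.415 M⁻¹ s⁻¹, and dies unaided at 0.00216 s⁻¹.

    J + Q → J.Q (k1 = 0.415 M⁻¹ s⁻¹)
    Q + J → X + J, rate k2*[J]*[Q] (k2 = 1.78 M⁻¹ s⁻¹)
    J → E (k3 = 0.00216 s⁻¹)
    G + Q → G.Q (k4 = 0.296 M⁻¹ s⁻¹)
    Q + Z → J + X (k5 = 1.12 M⁻¹ s⁻¹)

the same everywhere: Q 12 mM; G 2.40 mM; Z 0.60 mM
- autumn: time 1.5 h
- dusk: time 3.0 h

* which of the two ends with the longer chains by the average number of monomer units in a chain (chains begun, living or dead) ("neither" if they lie within 10%) (autumn / dusk / neither)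
* average number of monomer units in a chain (chains begun, living or dead) at the end, autumn
* average number of monomer units in a chain (chains begun, living or dead) at the end, dusk

- the average divides the monomer in chains by the number of chains begun, living and dead together
- run time (autumn): 1.5 h

I drew the curve of c(X) against time by hand. At the start no J stood, so the slope was that of initiation, 0.484 mM min⁻¹. The knee followed from the lifetimes at charged Q: 74.4 s for Z, 140 s for J and 282 s for G. Each is far shorter than autumn's 1.5 h, so I expected the curve to reach its level well before either flask ended, and the two flasks to end alike.

That level is a matter of odds. I counted each Z as one chain with one unit, after which its end draws between adding and ending. The number of units added per cap, the ratio of the two constants, is the chain odds, 4.29. Dying matches capping at a crossover c(Q) of 5.20 mM. So the length, the kinetic chain length, is one unit plus the odds times c(Q)/(c(Q) + crossover).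

At charged Q this gave 3.99. But Q falls: G can take 2.40 mM, the chains about 2.39 mM and the caps about 0.418 mM. By this estimate about 6.79 mM was left, where the rule gave 3.43. The chains were made while c(Q) fell between these two amounts, so I committed to the middle, 3.71, for both flasks, which put the level of c(X) near 2.23 mM.

The forecast gave 3.73 for autumn (3.6 to 3.85) and 3.73 for dusk (3.6 to 3.85), and chose "neither", holding that “dusk's extra time adds nothing”.

The simulation gave 3.75 for autumn and 3.75 for dusk, so the choice was "neither". I applied the same rule to the flask like dusk but charged with 30 mM of Q, taking its end c(Q) from the simulation. The rule gave 4.66 at its charge. At the 81.1% of that charge left after 3.00 h, it gave 4.53. The middle of these was 4.60, and the simulated length of that flask was 4.59.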